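**Retrosynthetic overview**
1. Target ⇐ face-selective epoxidation of the enol double bond of a spiro enol lactone (ring E oxygenation last).
2. Spiro enol lactone ⇐ one-pot cascade: an α-acylbutenolide (the oxidised furan) becomes its 2-oxidofuran, the 1(10),3-diene shifts to the 1,3-dienolide, and C13 adds to C1 (vinylogous Michael). This closes ring C and sets C10, C1 and C13.
3. Cascade substrate ⇐ Weinreb amide plus a 3-metallated 2-silyloxyfuran; lactone ring D ⇐ carbonylative lactonisation of the C4 enol triflate onto C19-OH.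
4. 7α-OAc and 8α-CH3 ⇐ C8 ketone (methylenation, allylic oxidation, two face-selective reductions); C9 ⇐ deconjugative alkylation anti to C19.
5. Rings A and B ⇐ cyclohexane-1,3-dione, ethyl vinyl ketone and formaldehyde by a desymmetrising Robinson annulation. Ring order: A, B, D, C, then the epoxide on E.

Assumption: clerodane numbering is used throughout (ring A = C1–C5, C10; ring B = C5–C10; ring C = C1, C10, C9, C11–C13; ring D = 18,19-lactone; ring E = spiro 16,15-lactone), α/β follow the usual neo-clerodane drawing (H-10 β; C19, C20, C17 and 7-OAc α), and the given SMILES defines the absolute configuration.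

**Step 1**
Reactants: 1 cyclohexane-1,3-dione; 2 pent-1-en-3-one (ethyl vinyl ketone)
Product: 4 2-(hydroxymethyl)-2-(3-oxopentyl)cyclohexane-1,3-dione, via triketone 3 (not isolated)
Conditions: H2O, 25 °C; then 37% aq. CH2O, NaHCO3 (cat.), 0 → 25 °C
Reagents that add atoms: formaldehyde C=O
Why: Michael addition of the 1,3-dione to the enone in water is followed by a Tollens-type aldol with formaldehyde that can only occur at C2 of the 2-alkyl-1,3-dione, giving the prochiral quaternary carbon that becomes C5 with C19 already oxygenated (no stereocentre yet).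

**Step 2**
Reactants: 4 2-(hydroxymethyl)-2-(3-oxopentyl)cyclohexane-1,3-dione
Product: 5 2-[(tert-butyldimethylsilyloxy)methyl]-2-(3-oxopentyl)cyclohexane-1,3-dione
Conditions: t-BuMe2SiCl, imidazole, DMF, 0 °C
Reagents that add atoms: tert-butyldimethylsilyl chloride CC(C)(C)[Si](C)(C)Cl
Why: Standard silylation of the primary alcohol blocks retro-aldol loss of formaldehyde in the later basic steps (no stereocentre).

**Step 3**
Reactants: 5 2-[(tert-butyldimethylsilyloxy)methyl]-2-(3-oxopentyl)cyclohexane-1,3-dione
Product: 6 (4aR)-4a-[(tert-butyldimethylsilyloxy)methyl]-1-methyl-4,4a,7,8-tetrahydronaphthalene-2,5(3H,6H)-dione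
Conditions: D-phenylalanine (1 equiv), (1S)-(+)-10-camphorsulfonic acid (0.5 equiv), DMF, 30 → 70 °C
Reagents that add atoms: none
Why: Hajos–Parrish–Eder–Sauer–Wiechert desymmetrising intramolecular aldol condensation, in which the D-amino acid enamine attacks one enantiotopic ring carbonyl and sets C5 as R (mirror image of the L-amino acid series), completing the Robinson annulation of ring B onto ring A.

**Step 4**
Reactants: 6 (4aR)-enedione
Product: 7 C4 ethylene ketal of 6 (C8 enone kept)
Conditions: Me3SiOCH2CH2OSiMe3, Me3SiOTf (cat.), CH2Cl2, −78 → −20 °C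
Reagents that add atoms: 1,2-bis(trimethylsilyloxy)ethane C[Si](C)(C)OCCO[Si](C)(C)C
Why: Noyori ketalisation is selective for the saturated C4 ketone over the less electrophilic conjugated C8 ketone and spares the silyl ether (no new stereocentre).

**Step 5**
Reactants: 7 enone ketal; 8 2-bromo-N-methoxy-N-methylacetamide
Product: 9 β,γ-enone Weinreb amide (C4 ketal; 5α-CH2OTBS; C1=C10; C8 ketone; 9α-CH3; 9β-CH2C(O)N(OMe)Me)
Conditions: KOt-Bu, t-BuOH/THF, 0 °C; then 8, 0 → 25 °C
Reagents that add atoms: none
Why: Deconjugative α-alkylation of the thermodynamic dienolate puts the electrophile on C9 from the β face, anti to the pseudoaxial 5α-CH2OTBS group, so C9 gets the 9β side chain and 9α-methyl group while the double bond moves to C1=C10.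

**Step 6**
Reactants: 9 β,γ-enone Weinreb amide
Product: 10 8(17)-methylene compound (C8=CH2 in place of the ketone)
Conditions: Zn, CH2Br2, TiCl4, THF/CH2Cl2, 0 → 25 °C
Reagents that add atoms: dibromomethane BrCBr
Why: Takai–Lombardo methylenation is non-basic and works on hindered enolisable ketones while leaving the amide, ketal and silyl ether alone; the new carbon is C17.

**Step 7**
Reactants: 10 8(17)-methylene compound
Product: 12 8(17)-en-7-one, via allylic alcohol 11 (not isolated)
Conditions: SeO2 (0.5 equiv), t-BuOOH, CH2Cl2, 25 °C; then Dess–Martin periodinane, NaHCO3, CH2Cl2, 0 → 25 °C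
Reagents that add atoms: selenium dioxide O=[Se]=O (oxygen carrier); tert-butyl hydroperoxide CC(C)(C)OO (terminal oxygen source)
Why: The SeO2 ene/[2,3]-sigmatropic allylic oxidation can only take hydrogen from C7 (C9 is quaternary and the C1=C10 alkene has no hydrogen on the carbons attached to its more substituted end), and Dess–Martin oxidation converges both alcohol epimers on one enone, so no stereocentre needs control here.

**Step 8**
Reactants: 12 8(17)-en-7-one
Product: 13 C7 ketone with 8α-CH3
Conditions: H2 (1 atm), 10% Pd/C, EtOAc, 25 °C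
Reagents that add atoms: none
Why: Heterogeneous hydrogenation of the exocyclic enone delivers hydrogen to C8 from the β face because the α face is screened by the axial 9α-CH3 and 5α-CH2OTBS groups, giving the equatorial 8α-methyl group (also the thermodynamic epimer) while the hindered C1=C10 alkene is untouched.

**Step 9**
Reactants: 13 C7 ketone
Product: 15 7α-acetate, via lithium 7α-alkoxide 14 (not isolated)
Conditions: LiBH(s-Bu)3, THF, −78 °C; then Ac2O, DMAP, −78 → 25 °C
Reagents that add atoms: acetic anhydride CC(=O)OC(C)=O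
Why: The bulky hydride attacks the C7 ketone from the open β (equatorial) side because the α-axial path is blocked by the syn-axial C19 and C20 groups (the 11-keto steroid situation), and the resulting axial 7α-alkoxide is acetylated in situ (reductive acetylation) more readily than the free hindered alcohol.

**Step 10**
Reactants: 15 7α-acetate
Product: 16 7α-acetoxy-19-hydroxy-4-ketone
Conditions: 48% aq. HF, MeCN, 0 → 25 °C
Reagents that add atoms: water O
Why: Aqueous HF hydrolyses the dioxolane and cleaves the silyl ether in one operation, and the β-hydroxy ketone cannot dehydrate because C5 is quaternary (no stereocentre touched).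

**Step 11**
Reactants: 16 7α-acetoxy-19-hydroxy-4-ketone
Product: 19 19-hydroxy-1(10),3-dien-4-yl triflate, via trimethylsilyl ether 17 (not isolated), via silylated enol triflate 18 (not isolated)
Conditions: Me3SiCl, Et3N, CH2Cl2, 0 °C, evaporate; KN(SiMe3)2, THF, −78 °C; PhNTf2, −78 → 0 °C; 1 M HCl work-up
Reagents that add atoms: N-phenylbis(trifluoromethanesulfonimide) FC(F)(F)S(=O)(=O)N(c1ccccc1)S(=O)(=O)C(F)(F)F; chlorotrimethylsilane C[Si](C)(C)Cl (silicon present in 17 and 18 only)
Why: After transient O-silylation of C19-OH, the C4 ketone can only enolise toward C3 (C5 is quaternary), and O-triflation of the potassium enolate followed by acidic work-up gives the hydroxy enol triflate (no stereocentre touched).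

**Step 12**
Reactants: 19 hydroxy dienyl triflate
Product: 20 7α-acetoxy-1(10),3-dien-18,19-olide Weinreb amide
Conditions: Pd(PPh3)4 (5 mol %), CO (1 atm), Et3N, LiCl, DMF, 65 °C
Reagents that add atoms: carbon monoxide [C-]#[O+]
Why: Oxidative addition of the enol triflate, CO insertion and capture of the acyl–palladium species by C19-OH (carbonylative lactonisation) close ring D as the α-alkylidene lactone (no stereocentre formed).

**Step 13**
Reactants: 21 3-bromofuran-2(5H)-one
Product: 22 3-bromo-2-(triisopropylsilyloxy)furan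
Conditions: i-Pr3SiOTf, Et3N, CH2Cl2, 0 °C
Reagents that add atoms: triisopropylsilyl trifluoromethanesulfonate CC(C)[Si](OS(=O)(=O)C(F)(F)F)(C(C)C)C(C)C
Why: O-silylation of the butenolide dienolate gives the aromatic 2-silyloxyfuran, whose bulky silyl group suppresses oxygen-to-carbon silyl migration after metalation.

**Step 14**
Reactants: 20 dienolide Weinreb amide; 22 3-bromo-2-(triisopropylsilyloxy)furan
Product: 25 2-(triisopropylsilyloxy)furan-3-yl ketone (C12 ketone), via furyllithium 23 (not isolated), via furylmagnesium bromide 24 (not isolated)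
Conditions: 22, n-BuLi, THF, −78 °C; MgBr2·OEt2; then 20, −78 → −20 °C; aq. NH4Cl
Reagents that add atoms: none
Why: Bromine–lithium exchange and transmetalation give a furyl Grignard reagent that adds once to the Weinreb amide through the chelated tetrahedral intermediate (Weinreb ketone synthesis) faster than to the conjugated lactone or the hindered axial acetate (no stereocentre formed).

**Step 15**
Reactants: 25 silyloxyfuryl ketone
Product: 28 spiro enol lactone (7α-acetoxy-12-oxo-1,13-cyclo-neo-cleroda-3,14-diene-18,19:16,15-diolide), via acylbutenolide 26 (not isolated), via conjugated dienolide 27 (not isolated)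
Conditions: HF·pyridine, THF, 0 °C; then DBU (6 equiv), MeCN (0.005 M), 50 °C
Reagents that add atoms: none
Why: Proposed new method: fluoride unmasks the α-acylbutenolide, DBU deprotonates its γ-carbon to the aromatic 2-oxidofuran and also shuttles the C2 proton to C10 so that the skipped diene becomes the conjugated dienolide, whose C1 is attacked by C13 in a reversible 6-exo-trig vinylogous (1,6-) Michael addition that under thermodynamic control gives the all-chair, all-trans perhydrophenalene (10β-H, 1α-H) with the lactone carbonyl C16 axial and anti to the C12 carbonyl dipole; the closest known reactions are DBU isomerisation of skipped dienoates, intramolecular 1,6-Michael additions of β-dicarbonyl compounds and C3-alkylation of 2-oxidofurans.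

**Step 16**
Reactants: 28 spiro enol lactone
Product: 29 CNP0308057.1
Conditions: dimethyldioxirane, acetone/CH2Cl2, −20 → 0 °C
Reagents that add atoms: dimethyldioxirane CC1(C)OO1
Why: Dimethyldioxirane epoxidises only the electron-rich enol lactone double bond (the alkylidene lactone is electron-poor) and approaches the face of ring E that looks toward the flat C12 carbonyl, not the face covered by C2H2 and ring A, giving the 14,15-epoxide syn to C12 under neutral conditions that the labile acyloxy epoxide tolerates.

**Compound list**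
1 | cyclohexane-1,3-dione | O=C1CCCC(=O)C1 | starting material
2 | pent-1-en-3-one (ethyl vinyl ketone) | CCC(=O)C=C | starting material
3 | 2-(3-oxopentyl)cyclohexane-1,3-dione (not isolated) | CCC(=O)CCC1C(=O)CCCC1=O | intermediate
4 | 2-(hydroxymethyl)-2-(3-oxopentyl)cyclohexane-1,3-dione | CCC(=O)CCC1(CO)C(=O)CCCC1=O | intermediate
5 | 2-[(tert-butyldimethylsilyloxy)methyl]-2-(3-oxopentyl)cyclohexane-1,3-dione | CCC(=O)CCC1(CO[Si](C)(C)C(C)(C)C)C(=O)CCCC1=O | intermediate
6 | (4aR)-4a-[(tert-butyldimethylsilyloxy)methyl]-1-methyl-4,4a,7,8-tetrahydronaphthalene-2,5(3H,6H)-dione (C4 and C8 ketones, C9=C10, 5α-CH2OTBS) | CC1=C2CCCC(=O)[C@]2(CO[Si](C)(C)C(C)(C)C)CCC1=O | intermediate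
7 | C4 ethylene ketal (1,3-dioxolane) of 6, C8 enone retained | CC1=C2CCCC3(OCCO3)[C@]2(CO[Si](C)(C)C(C)(C)C)CCC1=O | intermediate
8 | 2-bromo-N-methoxy-N-methylacetamide | CON(C)C(=O)CBr | starting material
9 | bicyclic β,γ-enone: C4 ethylene ketal, 5α-CH2OTBS, C1=C10, C8 ketone, 9α-CH3, 9β-CH2C(O)N(OMe)Me | CON(C)C(=O)C[C@@]1(C)C(=O)CC[C@]2(CO[Si](C)(C)C(C)(C)C)C1=CCCC23OCCO3 | intermediate
10 | as 9 with C8=C17H2 (exocyclic methylene) in place of the ketone | CON(C)C(=O)C[C@@]1(C)C(=C)CC[C@]2(CO[Si](C)(C)C(C)(C)C)C1=CCCC23OCCO3 | intermediate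
11 | as 10 with 7-OH, both epimers (not isolated) | CON(C)C(=O)C[C@@]1(C)C(=C)C(O)C[C@]2(CO[Si](C)(C)C(C)(C)C)C1=CCCC23OCCO3 | intermediate
12 | as 10 with a C7 ketone (8(17)-en-7-one) | CON(C)C(=O)C[C@@]1(C)C(=C)C(=O)C[C@]2(CO[Si](C)(C)C(C)(C)C)C1=CCCC23OCCO3 | intermediate
13 | C7 ketone with 8α-CH3 (8β-H) | CON(C)C(=O)C[C@@]1(C)[C@H](C)C(=O)C[C@]2(CO[Si](C)(C)C(C)(C)C)C1=CCCC23OCCO3 | intermediate
14 | lithium 7α-alkoxide from 13 (not isolated) | [Li+].CON(C)C(=O)C[C@@]1(C)[C@H](C)[C@H]([O-])C[C@]2(CO[Si](C)(C)C(C)(C)C)C1=CCCC23OCCO3 | intermediate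
15 | 7α-acetate (8α-CH3, C4 ketal, 5α-CH2OTBS, C1=C10) | CON(C)C(=O)C[C@@]1(C)[C@H](C)[C@H](OC(C)=O)C[C@]2(CO[Si](C)(C)C(C)(C)C)C1=CCCC23OCCO3 | intermediate
16 | 7α-acetoxy-19-hydroxy-4-ketone (C1=C10) | CON(C)C(=O)C[C@@]1(C)[C@H](C)[C@H](OC(C)=O)C[C@]2(CO)C1=CCCC2=O | intermediate
17 | 19-O-trimethylsilyl ether of 16 (not isolated) | CON(C)C(=O)C[C@@]1(C)[C@H](C)[C@H](OC(C)=O)C[C@]2(CO[Si](C)(C)C)C1=CCCC2=O | intermediate
18 | C3=C4 enol triflate of 17 (not isolated) | CON(C)C(=O)C[C@@]1(C)[C@H](C)[C@H](OC(C)=O)C[C@]2(CO[Si](C)(C)C)C1=CCC=C2OS(=O)(=O)C(F)(F)F | intermediate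
19 | 7α-acetoxy-19-hydroxy-1(10),3-dien-4-yl triflate | CON(C)C(=O)C[C@@]1(C)[C@H](C)[C@H](OC(C)=O)C[C@]2(CO)C1=CCC=C2OS(=O)(=O)C(F)(F)F | intermediate
20 | 7α-acetoxy-1(10),3-dien-18,19-olide with 9β-CH2C(O)N(OMe)Me | CON(C)C(=O)C[C@@]1(C)[C@H](C)[C@H](OC(C)=O)C[C@@]23COC(=O)C2=CCC=C13 | intermediate
21 | 3-bromofuran-2(5H)-one | O=C1OCC=C1Br | starting material
22 | 3-bromo-2-(triisopropylsilyloxy)furan | CC(C)[Si](Oc1occc1Br)(C(C)C)C(C)C | intermediate
23 | [2-(triisopropylsilyloxy)furan-3-yl]lithium (not isolated) | CC(C)[Si](Oc1occc1[Li])(C(C)C)C(C)C | intermediate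
24 | [2-(triisopropylsilyloxy)furan-3-yl]magnesium bromide (not isolated) | CC(C)[Si](Oc1occc1[Mg]Br)(C(C)C)C(C)C | intermediate
25 | as 20 with the amide replaced by a 2-(triisopropylsilyloxy)furan-3-yl ketone at C12 | CC(C)[Si](Oc1occc1C(=O)C[C@@]1(C)[C@H](C)[C@H](OC(C)=O)C[C@@]23COC(=O)C2=CCC=C13)(C(C)C)C(C)C | intermediate
26 | 7α-acetoxy-12-oxo-neo-cleroda-1(10),3,13-triene-18,19:16,15-diolide (not isolated) | O=C1OCC=C1C(=O)C[C@@]1(C)[C@H](C)[C@H](OC(C)=O)C[C@@]23COC(=O)C2=CCC=C13 | intermediate
27 | 7α-acetoxy-12-oxo-neo-cleroda-1,3,13-triene-18,19:16,15-diolide, 10β-H (not isolated) | O=C1OCC=C1C(=O)C[C@@]1(C)[C@H](C)[C@H](OC(C)=O)C[C@@]23COC(=O)C2=CC=C[C@H]13 | intermediate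
28 | 7α-acetoxy-12-oxo-1,13-cyclo-neo-cleroda-3,14-diene-18,19:16,15-diolide (1α-H, 10β-H, C16 β-axial at spiro C13) | CC(=O)O[C@@H]1C[C@@]23COC(=O)C2=CC[C@@H]2[C@@H]3[C@@](C)(CC(=O)[C@]23C(=O)OC=C3)[C@@H]1C | intermediate
29 | CNP0308057.1 (14,15-epoxide of 28, oxygen syn to C12) | CC(=O)O[C@@H]1C[C@@]23COC(=O)C2=CC[C@@H]2[C@@H]3[C@@](C)(CC(=O)[C@]23C(=O)O[C@H]2O[C@H]23)[C@@H]1C | target

**Totals**
Total step count: 16. Longest linear sequence: 15 (steps 1–12 and 14–16; step 13 makes the furan reagent).

**Steps most likely to fail**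

Step 15 (cascade). The diene may not isomerise cleanly, or C10/C1/C13 may not all reach the natural configuration. Fallback, setting out from 25 and returning at 28: treat 25 with DBU alone, keeping the silyl ether, so that only the diene isomerises to the conjugated 10β-H dienolide silyloxyfuran F3. Its C10 configuration can then be checked, and corrected by equilibration or separation, before any C–C bond is made. BF3·OEt2 in CH2Cl2 at −78 °C then triggers an intramolecular vinylogous Mukaiyama–Michael addition of the silyloxyfuran C3 to C1, and loss of the silyl group gives 28.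

Step 14 (acylation). The hindered furyl Grignard reagent may add slowly or attack the lactone. Fallback, setting out from 20 and returning at 26: reduce the Weinreb amide with Cp2Zr(H)Cl in THF to the C12 aldehyde F1. Couple it with 21 under Nozaki–Hiyama–Kishi conditions (CrCl2, NiCl2 cat., DMF), which tolerate the lactone and acetate, to give the α-(1-hydroxyalkyl)butenolide F2. Oxidise with Dess–Martin periodinane to 26, which then only needs the DBU stage of step 15.

Step 16 (epoxidation). The dioxirane may attack the other face of ring E. Fallback, setting out from 28 and returning at 29: N-bromosuccinimide in wet THF puts bromine on C14 from the face the dioxirane preferred and water on C15 anti to it, giving the bromo hemiacetal F4. Ag2O then closes the oxirane with inversion at C14, so the epoxide oxygen ends on the face opposite to that of the direct epoxidation, giving 29.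

**Further compounds**
F1 | step 14 | C12 aldehyde: 7α-acetoxy-1(10),3-dien-18,19-olide with 9β-CH2CHO | O=CC[C@@]1(C)[C@H](C)[C@H](OC(C)=O)C[C@@]23COC(=O)C2=CCC=C13
F2 | step 14 | 12-hydroxy precursor of 26 (α-(1-hydroxyalkyl)butenolide, C12 epimers) | O=C1OCC=C1C(O)C[C@@]1(C)[C@H](C)[C@H](OC(C)=O)C[C@@]23COC(=O)C2=CCC=C13
F3 | step 15 | 10β-H conjugated 1,3-dienolide isomer of 25 (silyloxyfuran retained) | CC(C)[Si](Oc1occc1C(=O)C[C@@]1(C)[C@H](C)[C@H](OC(C)=O)C[C@@]23COC(=O)C2=CC=C[C@H]13)(C(C)C)C(C)C
F4 | step 16 | 14-bromo-15-hydroxy lactone from 28 (Br on the C1 face, OH on the C12 face of ring E) | CC(=O)O[C@@H]1C[C@@]23COC(=O)C2=CC[C@@H]2[C@@H]3[C@@](C)(CC(=O)[C@]23C(=O)O[C@@H](O)[C@@H]3Br)[C@@H]1C
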